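**Retrosynthetic overview**

1. Last bond: the C7–O ester. The bicyclic 3,7-diol is acylated with (E)-4-oxooct-2-enoic acid, itself one step from hexan-2-one and glyoxylic acid.
2. Both rings come from C–O bond formation on one acyclic epoxy imide. The C8 hydroxyl opens the C4–C5 epoxide at tertiary C4 with inversion (oxane ring first); the C5 hydroxyl released then acylates itself on C1 (δ-lactone second). The trans ring fusion follows from the (E)-alkene and anti opening.
3. The epoxide comes from hydroxyl-directed epoxidation of the (E)-trisubstituted alkene; C2–C3 comes from an auxiliary-controlled anti-aldol of a propionimide with an (E)-2-methyl enal.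
4. The enal comes from cross-metathesis of a homoallylic alcohol with methacrolein; C6–C7 comes from (Z)-crotylboration of O-silyl (S)-lactaldehyde (C8 from ethyl (S)-lactate).

Assumption and numbering: the target is taken exactly as the SMILES gives it; carbons are numbered C1 (lactone C=O), C2 (Me), C3 (OH), C4 (Me, ring O), C5 (lactone O), C6 (Me), C7 (O-acyl), C8 (ring O), C9 (methyl); the crotylboronate and the propionimide are bought.

**Route**

Step 1
Reactants: 1 ethyl (S)-lactate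
Product: 2 ethyl (2S)-2-[(tert-butyldimethylsilyl)oxy]propanoate
Conditions: TBSCl, imidazole, DMF, 23 °C
Reagents that add atoms: tert-butyldimethylsilyl chloride, CC(C)(C)[Si](C)(C)Cl
Why: O-silylation of the secondary alcohol; the lactate stereocentre (future C8, S) is not touched.

Step 2
Reactants: 2 ethyl (2S)-2-[(tert-butyldimethylsilyl)oxy]propanoate
Product: 3 (2S)-2-[(tert-butyldimethylsilyl)oxy]propanal
Conditions: i-Bu2AlH, CH2Cl2, −78 °C; aqueous potassium sodium tartrate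
Reagents that add atoms: none
Why: DIBAL-H partial reduction of the ester stops at the aldehyde through the stable tetrahedral aluminium hemiacetal at −78 °C; the aldehyde is used at once to avoid epimerisation.

Step 3
Reactants: 3 (2S)-2-[(tert-butyldimethylsilyl)oxy]propanal; 4 (Z)-crotylboronic acid pinacol ester
Product: 6 (2S,3R,4S)-2-[(tert-butyldimethylsilyl)oxy]-4-methylhex-5-en-3-ol, via pinacol borate ester 5 (not isolated)
Conditions: toluene, 4 Å molecular sieves, 23 °C, 48 h; aqueous NaHCO3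
Reagents that add atoms: none
Why: Crotylboration through a closed chair (Zimmerman–Traxler) transition state: the (Z)-boronate gives the C6/C7 syn relation, and Felkin–Anh (Cornforth) attack on the Re face of the α-silyloxy aldehyde gives the C7/C8 anti relation.

Step 4
Reactants: 6 (2S,3R,4S)-2-[(tert-butyldimethylsilyl)oxy]-4-methylhex-5-en-3-ol; 7 methacrolein
Product: 8 (2E,4S,5R,6S)-6-[(tert-butyldimethylsilyl)oxy]-5-hydroxy-2,4-dimethylhept-2-enal
Conditions: second-generation Hoveyda–Grubbs catalyst (5 mol %), 7 (8 equiv), CH2Cl2, 40 °C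
Reagents that add atoms: none
Why: Olefin cross-metathesis of the terminal alkene with excess methacrolein gives the trisubstituted (E)-enal under thermodynamic control; no stereocentre is touched.

Step 5
Reactants: 8 (2E,4S,5R,6S)-6-[(tert-butyldimethylsilyl)oxy]-5-hydroxy-2,4-dimethylhept-2-enal; 9 (4S)-4-benzyl-3-propanoyl-1,3-oxazolidin-2-one
Product: 11 (4S)-4-benzyl-3-[(2R,3S,4E,6S,7R,8S)-8-[(tert-butyldimethylsilyl)oxy]-3,7-dihydroxy-2,4,6-trimethylnon-4-enoyl]-1,3-oxazolidin-2-one, via bis-trimethylsilyl ether 10 (not isolated)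
Conditions: MgCl2 (0.2 equiv), Et3N, Me3SiCl, EtOAc, 23 °C; then CF3CO2H, MeOH, 0 °C
Reagents that add atoms: none
Why: Evans magnesium-halide-catalysed anti-aldol: the chelated (Z)-magnesium enolate of the (S)-imide adds to the non-enolisable enal through a boat transition state, setting C2 (R) and C3 (S) anti under auxiliary control; transient O-silylation turns the catalyst over and masks the C7 hydroxyl.

Step 6
Reactants: 11 (4S)-4-benzyl-3-[(2R,3S,4E,6S,7R,8S)-8-[(tert-butyldimethylsilyl)oxy]-3,7-dihydroxy-2,4,6-trimethylnon-4-enoyl]-1,3-oxazolidin-2-one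
Product: 12 (4S)-4-benzyl-3-[(2R,3S,4S,5S,6R,7R,8S)-8-[(tert-butyldimethylsilyl)oxy]-4,5-epoxy-3,7-dihydroxy-2,4,6-trimethylnonanoyl]-1,3-oxazolidin-2-one
Conditions: VO(acac)2 (5 mol %), t-BuOOH, CH2Cl2, 0 °C; aqueous Na2S2O3, silica filtration
Reagents that add atoms: tert-butyl hydroperoxide, CC(C)(C)OO
Why: Hydroxyl-directed vanadium-catalysed epoxidation of the allylic alcohol: allylic 1,2-strain with the C4 methyl favours the erythro epoxy alcohol, which puts the epoxide oxygen on the face that becomes C5–O; the (E)-geometry fixes the C4/C5 relation, and the C8 silyl ether keeps that oxygen from opening the vanadium-bound epoxide.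

Step 7
Reactants: 12 (4S)-4-benzyl-3-[(2R,3S,4S,5S,6R,7R,8S)-8-[(tert-butyldimethylsilyl)oxy]-4,5-epoxy-3,7-dihydroxy-2,4,6-trimethylnonanoyl]-1,3-oxazolidin-2-one
Product: 15 (2S,3R,4R,4aS,7R,8S,8aR)-3,8-dihydroxy-2,4,7,8a-tetramethyl-2,3,4,4a,7,8-hexahydropyrano[3,2-b]pyran-6-one, via desilylated epoxy triol 13 (not isolated), via hydroxy-oxane imide 14 (not isolated)
Conditions: camphorsulfonic acid (0.3 equiv), (CF3)2CHOH–H2O (50:1), 0 → 40 °C
Reagents that add atoms: none
Why: Proposed new method: a fluoroalcohol-promoted desilylative 6-endo epoxide-opening/acyl-transfer cascade on an anti-aldol-derived 2,3-epoxy alcohol carrying an N-acyloxazolidinone – the strongly ionising, non-coordinating, hydrogen-bond-donating medium removes the silyl group and loosens the tertiary C4–O bond of the protonated epoxide (no metal chelate to the C3 hydroxyl, which would steer attack to C5), so the C8 hydroxyl attacks C4 with inversion through a chair with C6-methyl, C7-hydroxyl and C8-methyl all equatorial, forming the ring C–O bond and setting C4 while C5 keeps the epoxide oxygen; the freed C5 hydroxyl then attacks the imide carbonyl and expels the oxazolidinone to give the trans-fused δ-lactone, which makes the sequence irreversible; the closest known reaction types are the acid-mediated 6-endo cyclisation of methyl-bearing hydroxy epoxides, fluoroalcohol-promoted endo-selective epoxide-opening cascades and the lactonisation of δ-hydroxy N-acyloxazolidinones with loss of the auxiliary.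

Step 8
Reactants: 16 hexan-2-one; 17 glyoxylic acid monohydrate
Product: 18 (2E)-4-oxooct-2-enoic acid
Conditions: pyrrolidine, AcOH, MeOH, 60 °C
Reagents that add atoms: none
Why: Amine-mediated aldol condensation: the less substituted enamine of the methyl ketone adds to glyoxylic acid and dehydration gives the (E)-4-oxo-enoic acid under thermodynamic control.

Step 9
Reactants: 15 (2S,3R,4R,4aS,7R,8S,8aR)-3,8-dihydroxy-2,4,7,8a-tetramethyl-2,3,4,4a,7,8-hexahydropyrano[3,2-b]pyran-6-one; 18 (2E)-4-oxooct-2-enoic acid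
Product: 19 botcinin I
Conditions: DCC, DMAP (0.1 equiv), CH2Cl2, −20 → 0 °C
Reagents that add atoms: none
Why: Steglich esterification; the equatorial C7 hydroxyl (flanked by two CH(CH3) carbons) should be acylated before the C3 hydroxyl, which is neopentylic next to quaternary C4 and flanked by the C2 methyl; no stereocentre is touched.

**Compound list**

1 | ethyl (2S)-2-hydroxypropanoate (ethyl (S)-lactate) | CCOC(=O)[C@H](C)O | starting material
2 | ethyl (2S)-2-[(tert-butyldimethylsilyl)oxy]propanoate | CCOC(=O)[C@H](C)O[Si](C)(C)C(C)(C)C | intermediate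
3 | (2S)-2-[(tert-butyldimethylsilyl)oxy]propanal | C[C@H](O[Si](C)(C)C(C)(C)C)C=O | intermediate
4 | 2-[(2Z)-but-2-en-1-yl]-4,4,5,5-tetramethyl-1,3,2-dioxaborolane ((Z)-crotylboronic acid pinacol ester) | C/C=C\CB1OC(C)(C)C(C)(C)O1 | starting material
5 | 2-{[(2S,3R,4S)-2-[(tert-butyldimethylsilyl)oxy]-4-methylhex-5-en-3-yl]oxy}-4,4,5,5-tetramethyl-1,3,2-dioxaborolane | C[C@H](O[Si](C)(C)C(C)(C)C)[C@H](OB1OC(C)(C)C(C)(C)O1)[C@@H](C)C=C | intermediate
6 | (2S,3R,4S)-2-[(tert-butyldimethylsilyl)oxy]-4-methylhex-5-en-3-ol | C[C@H](O[Si](C)(C)C(C)(C)C)[C@H](O)[C@@H](C)C=C | intermediate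
7 | 2-methylprop-2-enal (methacrolein) | CC(=C)C=O | starting material
8 | (2E,4S,5R,6S)-6-[(tert-butyldimethylsilyl)oxy]-5-hydroxy-2,4-dimethylhept-2-enal | C[C@H](O[Si](C)(C)C(C)(C)C)[C@H](O)[C@@H](C)/C=C(\C)C=O | intermediate
9 | (4S)-4-benzyl-3-propanoyl-1,3-oxazolidin-2-one | CCC(=O)N1C(=O)OC[C@@H]1Cc1ccccc1 | starting material
10 | (4S)-4-benzyl-3-[(2R,3S,4E,6S,7R,8S)-8-[(tert-butyldimethylsilyl)oxy]-2,4,6-trimethyl-3,7-bis[(trimethylsilyl)oxy]non-4-enoyl]-1,3-oxazolidin-2-one | C[C@H](O[Si](C)(C)C(C)(C)C)[C@H](O[Si](C)(C)C)[C@@H](C)/C=C(\C)[C@@H](O[Si](C)(C)C)[C@@H](C)C(=O)N1C(=O)OC[C@@H]1Cc1ccccc1 | intermediate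
11 | (4S)-4-benzyl-3-[(2R,3S,4E,6S,7R,8S)-8-[(tert-butyldimethylsilyl)oxy]-3,7-dihydroxy-2,4,6-trimethylnon-4-enoyl]-1,3-oxazolidin-2-one | C[C@H](O[Si](C)(C)C(C)(C)C)[C@H](O)[C@@H](C)/C=C(\C)[C@@H](O)[C@@H](C)C(=O)N1C(=O)OC[C@@H]1Cc1ccccc1 | intermediate
12 | (4S)-4-benzyl-3-[(2R,3S,4S,5S,6R,7R,8S)-8-[(tert-butyldimethylsilyl)oxy]-4,5-epoxy-3,7-dihydroxy-2,4,6-trimethylnonanoyl]-1,3-oxazolidin-2-one | C[C@H](O[Si](C)(C)C(C)(C)C)[C@H](O)[C@@H](C)[C@@H]1O[C@@]1(C)[C@@H](O)[C@@H](C)C(=O)N1C(=O)OC[C@@H]1Cc1ccccc1 | intermediate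
13 | (4S)-4-benzyl-3-[(2R,3S,4S,5S,6R,7R,8S)-4,5-epoxy-3,7,8-trihydroxy-2,4,6-trimethylnonanoyl]-1,3-oxazolidin-2-one | C[C@H](O)[C@H](O)[C@@H](C)[C@@H]1O[C@@]1(C)[C@@H](O)[C@@H](C)C(=O)N1C(=O)OC[C@@H]1Cc1ccccc1 | intermediate
14 | (4S)-4-benzyl-3-{(2R,3S)-3-[(2S,3S,4R,5R,6S)-3,5-dihydroxy-2,4,6-trimethyloxan-2-yl]-3-hydroxy-2-methylpropanoyl}-1,3-oxazolidin-2-one | O[C@@H]1[C@@H](C)[C@H](O)[C@@](C)([C@@H](O)[C@@H](C)C(=O)N2C(=O)OC[C@@H]2Cc2ccccc2)O[C@H]1C | intermediate
15 | (2S,3R,4R,4aS,7R,8S,8aR)-3,8-dihydroxy-2,4,7,8a-tetramethyl-2,3,4,4a,7,8-hexahydropyrano[3,2-b]pyran-6-one | O[C@@H]1[C@@H](C)[C@@H]2OC(=O)[C@H](C)[C@H](O)[C@@]2(C)O[C@H]1C | intermediate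
16 | hexan-2-one | CCCCC(C)=O | starting material
17 | glyoxylic acid monohydrate (2,2-dihydroxyacetic acid) | OC(O)C(=O)O | starting material
18 | (2E)-4-oxooct-2-enoic acid | CCCCC(=O)/C=C/C(=O)O | intermediate
19 | botcinin I, [(2S,3R,4R,4aS,7R,8S,8aR)-8-hydroxy-2,4,7,8a-tetramethyl-6-oxo-2,3,4,4a,7,8-hexahydropyrano[3,2-b]pyran-3-yl] (2E)-4-oxooct-2-enoate | CCCCC(=O)/C=C/C(=O)O[C@@H]1[C@@H](C)[C@@H]2OC(=O)[C@H](C)[C@H](O)[C@@]2(C)O[C@H]1C | target

**Step count**

Total: 9 steps. Longest linear sequence: 8 steps (steps 1–7 and 9); step 8 is a one-step side branch.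

**The three steps most likely to fail**

Step 7 (the proposed new step) is the main risk. The C8 hydroxyl may attack C5 instead (5-exo, giving an oxolane), which is the usual preference of acyclic 4,5-epoxy alcohols and is made more likely here because the C3 hydroxyl inductively deactivates C4. The C7 hydroxyl or the imide carbonyl may also capture C4, or a 1,2-hydride shift may give a ketone.

The fallback uses known chemistry, sets out from 8 and comes back at 14, which lactonises to 15. Enal 8 is methylenated (Ph3P=CH2, THF, 0 °C) to (2S,3R,4S,5E)-2-[(tert-butyldimethylsilyl)oxy]-4,6-dimethylocta-5,7-dien-3-ol F1. Shi epoxidation with the L-fructose-derived ketone catalyst (KHSO5, K2CO3, MeCN–CH2(OMe)2–aqueous buffer, 0 °C) oxidises only the trisubstituted alkene, from the required face, to the vinyl epoxide (2S,3R,4R)-2-[(tert-butyldimethylsilyl)oxy]-4-[(2S,3S)-3-ethenyl-3-methyloxiran-2-yl]pentan-3-ol F2. n-Bu4NF removes the silyl group to give (2S,3R,4R)-4-[(2S,3S)-3-ethenyl-3-methyloxiran-2-yl]pentane-2,3-diol F3. Camphorsulfonic acid in CH2Cl2 then closes the ring 6-endo at the allylic tertiary carbon (hydroxy vinyl-epoxide cyclisation) to (2R,3S,4R,5R,6S)-2-ethenyl-2,4,6-trimethyloxane-3,5-diol F4. Ozonolysis (O3, then Me2S) gives (2S,3S,4R,5R,6S)-3,5-dihydroxy-2,4,6-trimethyloxane-2-carbaldehyde F5. The MgCl2-catalysed anti-aldol of this non-enolisable aldehyde with 9 (Et3N, Me3SiCl; then CF3CO2H, MeOH) gives 14, and acid closes the lactone to 15.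

Step 9 may give mixtures of the 7-ester, the 3-ester and the diester, since both hydroxyls are hindered secondary alcohols. The fallback sets out from 15 and comes back at 19. Both hydroxyls are silylated (Et3SiOTf, 2,6-lutidine) to (2S,3R,4S,4aS,7R,8S,8aS)-2,4,7,8a-tetramethyl-3,8-bis[(triethylsilyl)oxy]-2,3,4,4a,7,8-hexahydropyrano[3,2-b]pyran-6-one F6. The less hindered C7 silyl ether is cleaved (pyridinium tosylate, MeOH, 0 °C) to (2S,3R,4R,4aS,7R,8S,8aS)-3-hydroxy-2,4,7,8a-tetramethyl-8-[(triethylsilyl)oxy]-2,3,4,4a,7,8-hexahydropyrano[3,2-b]pyran-6-one F7. Esterification with 18 (DCC, DMAP) gives [(2S,3R,4R,4aS,7R,8S,8aS)-2,4,7,8a-tetramethyl-6-oxo-8-[(triethylsilyl)oxy]-2,3,4,4a,7,8-hexahydropyrano[3,2-b]pyran-3-yl] (2E)-4-oxooct-2-enoate F8, and HF·pyridine in THF then frees the C3 hydroxyl to give 19.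

Step 5 may suffer because enal 8 has a γ-hydrogen at C6: Et3N/Me3SiCl could form the silyl dienol ether (epimerising C6 or scrambling the alkene), and the β,β-branched enal may react slowly. The fallback sets out from 6 (with bought 7 and 9) and comes back at 11. The same anti-aldol is run on methacrolein 7, a simple α-substituted acrolein with no γ-hydrogen, to give (4S)-4-benzyl-3-[(2R,3S)-3-hydroxy-2,4-dimethylpent-4-enoyl]-1,3-oxazolidin-2-one F9. Cross-metathesis of excess F9 with 6 (second-generation Hoveyda–Grubbs catalyst, CH2Cl2, 40 °C) then joins the fragments at C4=C5 and gives 11 directly, replacing steps 4 and 5.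

**Further compounds**

F1 | step 7 | (2S,3R,4S,5E)-2-[(tert-butyldimethylsilyl)oxy]-4,6-dimethylocta-5,7-dien-3-ol | C[C@H](O[Si](C)(C)C(C)(C)C)[C@H](O)[C@@H](C)/C=C(\C)C=C
F2 | step 7 | (2S,3R,4R)-2-[(tert-butyldimethylsilyl)oxy]-4-[(2S,3S)-3-ethenyl-3-methyloxiran-2-yl]pentan-3-ol | C[C@H](O[Si](C)(C)C(C)(C)C)[C@H](O)[C@@H](C)[C@@H]1O[C@@]1(C)C=C
F3 | step 7 | (2S,3R,4R)-4-[(2S,3S)-3-ethenyl-3-methyloxiran-2-yl]pentane-2,3-diol | C[C@H](O)[C@H](O)[C@@H](C)[C@@H]1O[C@@]1(C)C=C
F4 | step 7 | (2R,3S,4R,5R,6S)-2-ethenyl-2,4,6-trimethyloxane-3,5-diol | O[C@@H]1[C@@H](C)[C@H](O)[C@@](C)(C=C)O[C@H]1C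
F5 | step 7 | (2S,3S,4R,5R,6S)-3,5-dihydroxy-2,4,6-trimethyloxane-2-carbaldehyde | O[C@@H]1[C@@H](C)[C@H](O)[C@@](C)(C=O)O[C@H]1C
F6 | step 9 | (2S,3R,4S,4aS,7R,8S,8aS)-2,4,7,8a-tetramethyl-3,8-bis[(triethylsilyl)oxy]-2,3,4,4a,7,8-hexahydropyrano[3,2-b]pyran-6-one | CC[Si](CC)(CC)O[C@@H]1[C@@H](C)[C@@H]2OC(=O)[C@H](C)[C@H](O[Si](CC)(CC)CC)[C@@]2(C)O[C@H]1C
F7 | step 9 | (2S,3R,4R,4aS,7R,8S,8aS)-3-hydroxy-2,4,7,8a-tetramethyl-8-[(triethylsilyl)oxy]-2,3,4,4a,7,8-hexahydropyrano[3,2-b]pyran-6-one | O[C@@H]1[C@@H](C)[C@@H]2OC(=O)[C@H](C)[C@H](O[Si](CC)(CC)CC)[C@@]2(C)O[C@H]1C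
F8 | step 9 | [(2S,3R,4R,4aS,7R,8S,8aS)-2,4,7,8a-tetramethyl-6-oxo-8-[(triethylsilyl)oxy]-2,3,4,4a,7,8-hexahydropyrano[3,2-b]pyran-3-yl] (2E)-4-oxooct-2-enoate | CCCCC(=O)/C=C/C(=O)O[C@@H]1[C@@H](C)[C@@H]2OC(=O)[C@H](C)[C@H](O[Si](CC)(CC)CC)[C@@]2(C)O[C@H]1C
F9 | step 5 | (4S)-4-benzyl-3-[(2R,3S)-3-hydroxy-2,4-dimethylpent-4-enoyl]-1,3-oxazolidin-2-one | C=C(C)[C@@H](O)[C@@H](C)C(=O)N1C(=O)OC[C@@H]1Cc1ccccc1
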